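3 questions stand on this flask, and you can reach them through one number.

| setting | autumn | winter | flask |
|---|---|---|---|
| starting material | 1 M | 1 M | 1.0 M |
| gas phase | 54 mM (held) | 54 mM (held) | 54 mM (held) |
| catalyst | 6.5 mM | 9.8 mM | 13 mM |
| remark | run made earlier | run made earlier |  |
| time |  |  | 15 h |

| run | time / h | target / % | starting material / % |
|---|---|---|---|
| autumn | 0.833 | 0.7 | 99.8 |
| autumn | 2.50 | 3.1 | 96.3 |
| autumn | 4.00 | 6.1 | 93.8 |
| autumn | 6.00 | 9.1 | 90.1 |
| autumn | 10.0 | 14.7 | 84.0 |
| winter | 0.667 | 0.5 | 98.8 |
| winter | 1.33 | 1.7 | 97.8 |
| winter | 2.50 | 4.9 | 94.8 |
| winter | 5.00 | 10.4 | 89.1 |
| winter | 10.0 | 19.0 | 78.7 |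

(each reading ± 0.3 percentage points)

* the target standing at 15 h, as a percentage of the starting material charged
* the change that raises the amount of target at 15 h, in percent of the starting material charged most ("none" if none brings more than 2 percentage points) (alpha / theta / beta / none)
* amount of target at 15 h, in percent of the starting material charged, after alpha

- alpha: doubling the amount of catalyst, all else as stated
- theta: doubling the transfer coefficient of the gas phase, all else as stated
- beta: doubling the saturation concentration of gas phase, all else as stated

- at the start none of the gas phase is in solution

**Catalyst return.** From the autumn run to the winter run you multiply the catalyst by 1.51 but the target at 10.0 h by 1.29, so on a logarithmic scale the catalyst returns 0.625 of itself, less than one, and I read this as something besides the catalyst holding the target back, with gas supply as one candidate.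

**Demand number.** Take the demand number, the slowing that added catalyst meets as the two runs show it, put in the form of a Damköhler number, which grows with catalyst; the return equals one over one plus this number, so at this flask's catalyst it reads 0.978, a reading that carries the scatter of the runs and does not show how much of the slowing comes from gas supply.

**My reckoning.** Target goes as catalyst over one plus the number, which turns the winter run's last reading into 22.1 % for this flask at 10.0 h, and the winter run's growth carries that to 31.5 % at 15 h. Doubling catalyst multiplies this by 1.34, doubling transfer by 1.33 if I count the whole number as gas supply, and doubling saturation by 2 if the rate follows dissolved gas in proportion, more than either, so I choose beta.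

**One number?** No: the winter run's last reading falls 2.3 percentage points short of the charge, more than the scatter, so starting material goes elsewhere and my figure leans high.

**The forecast.** It gave 30 %, below mine, with beta best and 39 % after alpha: “Doubling saturation doubles dissolved gas at every point, so the rate doubles”.

**The flask.** It gives 28.7 %, beta best with 20 points gained, and 37.1 % after alpha.

    starting material + dissolved gas + catalyst ⇌ catalyst + target (K = 22.0 M⁻¹, k = 67.0 M⁻² h⁻¹)
    starting material + target → side product (k = 0.0150 M⁻¹ h⁻¹)
    gas phase ⇌ dissolved gas, rate k3*(csat - [dissolved gas]) (kL = 1.60 h⁻¹)

At 15 h this flask still makes target 5.05 times faster than it uses it up. The demand number's factor on 28.7 % gives 38.5 % after alpha, against 37.1 %.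

**Second flask.** Read at 4.0 h, the same flask should, by the number, hold 9.18 %, scaled from the autumn reading at that time; it holds 9.74 %.

Readings and results are simulated for an exercise.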